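**Plan**

- Retrosynthesis: the two ring C–prenyl bonds at the quaternary carbons C-7 and C-5 (benzofuran numbering) are cut first, which returns an aromatic acylphloroglucinol. The dihydrofuran bonds O1–C2 and C3–C3a are cut next, leaving a para-O-capped 3-methyl-isobutyrylphloroglucinol and an epoxy aldehyde from nerol.
- Forward: the six-membered ring is bought as 2,4,6-trihydroxytoluene, acylated and capped at the para oxygen. The C10 chain is joined and the dihydrofuran ring closed in one flask (reductive condensation, then 5-exo epoxide opening). Deprotection and two C-prenylations then dearomatise the ring.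
- Enabling feature: the only free ring carbon lies between the capped para oxygen and the free, ketone-chelated ortho hydroxyl (the future O1). Condensation, hydride addition and ring closure can therefore use only that oxygen, which ends up five atoms from the secondary epoxide carbon.
- Stereochemistry: one Sharpless epoxidation sets both side-chain centres (the quaternary epoxide carbon becomes the carbinol carbon; the CH carbon is inverted on ring closure to 2S). C-5 is set by a chiral palladium catalyst, C-7 by substrate control from C-5 and C-2.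

Key step: step 5

Remark: 8 and 13 are written as one tautomer each; positions in 10 to 14 follow benzofuran numbering (O1, C2, C3, C3a, C4, C5, C6, C7, C7a).

**Route**

Step 1
Reactants: 1 nerol, (2Z)-3,7-dimethylocta-2,6-dien-1-ol
Product: 2 (2R,3S)-2,3-epoxynerol, [(2R,3S)-3-methyl-3-(4-methylpent-3-en-1-yl)oxiran-2-yl]methanol
Conditions: Ti(OiPr)4 (10 mol %), D-(−)-diethyl tartrate (12 mol %), t-BuOOH (2 equiv, isooctane), 4 Å molecular sieves, CH2Cl2, −20 °C
Reagents that add atoms: tert-butyl hydroperoxide, CC(C)(C)OO
Why: Katsuki–Sharpless asymmetric epoxidation: the titanium tartrate binds the allylic hydroxyl, so only the 2,3-olefin reacts, and D-(−)-tartrate should deliver oxygen to the face that gives the 2R,3S cis-epoxide, which fixes both side-chain stereocentres of the target.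

Step 2
Reactants: 2 (2R,3S)-2,3-epoxynerol
Product: 3 (2S,3S)-3-methyl-3-(4-methylpent-3-en-1-yl)oxirane-2-carbaldehyde
Conditions: TEMPO (10 mol %), PhI(OAc)2 (1.1 equiv), CH2Cl2, 0 °C to rt; used crude
Reagents that add atoms: none
Why: Nitroxyl-catalysed oxidation of a primary alcohol to the aldehyde under near-neutral conditions should leave the epoxide and the trisubstituted olefin alone, and the α-carbon is an epoxide carbon that cannot enolise, so its configuration holds.

Step 3
Reactants: 4 2,4,6-trihydroxytoluene (2-methylbenzene-1,3,5-triol); 5 isobutyryl chloride (2-methylpropanoyl chloride)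
Product: 6 1-(2,4,6-trihydroxy-3-methylphenyl)-2-methylpropan-1-one
Conditions: AlCl3 (4 equiv), PhNO2/CH2Cl2, 0 °C to 60 °C; aq. HCl quench
Reagents that add atoms: none
Why: Friedel–Crafts acylation of the electron-rich triol: the two free ring positions are equivalent by symmetry, so a single ketone should form, and the acyl group deactivates the ring against a second acylation.

Step 4
Reactants: 6 1-(2,4,6-trihydroxy-3-methylphenyl)-2-methylpropan-1-one
Product: 7 1-[2,6-dihydroxy-4-(methoxymethoxy)-3-methylphenyl]-2-methylpropan-1-one
Conditions: MOMCl (1.05 equiv), iPr2NEt (1.2 equiv), CH2Cl2, 0 °C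
Reagents that add atoms: chloromethyl methyl ether, COCCl
Why: O-alkylation with a hard electrophile should go first to the para hydroxyl, the most acidic one and the only one not held in the hydrogen bond to the ketone (selective etherification of acylphloroglucinols), and this cap later blocks ring closure through that oxygen.

Step 5
Reactants: 7 1-[2,6-dihydroxy-4-(methoxymethoxy)-3-methylphenyl]-2-methylpropan-1-one; 3 (2S,3S)-3-methyl-3-(4-methylpent-3-en-1-yl)oxirane-2-carbaldehyde
Product: 10 1-[(2S)-6-hydroxy-2-[(2S)-2-hydroxy-6-methylhept-5-en-2-yl]-4-(methoxymethoxy)-5-methyl-2,3-dihydro-1-benzofuran-7-yl]-2-methylpropan-1-one, via ortho-quinone methide 8 (not isolated), via epoxy phenol 9 (not isolated)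
Conditions: L-proline (20 mol %), diethyl 2,6-dimethyl-1,4-dihydropyridine-3,5-dicarboxylate (Hantzsch ester, 1.5 equiv), EtOH/CH2Cl2, 25 to 40 °C; then K2CO3 (0.5 equiv), MeOH, 40 °C
Reagents that add atoms: none
Why: Proposed new method: the free ring carbon C-5 of 7 adds to the amine-activated aldehyde and water is lost to give the ortho-quinone methide 8 through the 6-oxygen, the dihydropyridine transfers hydride to its exocyclic carbon to give phenol 9, and carbonate then lets the 6-phenoxide open the epoxide at its CH carbon; the closest known reaction types are the amine-catalysed three-component reductive alkylation of cyclic 1,3-diones and hydroxycoumarins with aldehydes and this hydride donor, and the base-induced cyclisation of ortho-(2,3-epoxyalkyl)phenols to 2-(1-hydroxyalkyl)-2,3-dihydrobenzofurans. The dihydrofuran closes in the 5-exo-tet mode by backside attack of oxygen on the secondary epoxide carbon. C-2 is therefore set by inversion of the epoxide CH carbon (2R in 9 to 2S in 10), and the carbinol carbon keeps the configuration of the quaternary epoxide carbon from step 1, so both centres are relayed from the Sharpless epoxide without a new control element. The step needs a choice between the two oxygens that flank the chain carbon: the methoxymethyl cap on the para oxygen leaves only the ketone-chelated 6-hydroxyl to form the quinone methide and to close the ring, and the 2-hydroxyl, para to the chain, cannot reach. It needs 5-exo over 6-endo opening, which the anionic oxygen nucleophile and the absence of acid should secure by directing attack to the less substituted carbon. It needs hydride transfer to outrun addition of a second arene to 8, which the excess of hydride donor and the bulk next to the exocyclic carbon are expected to secure.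

Step 6
Reactants: 10 1-[(2S)-6-hydroxy-2-[(2S)-2-hydroxy-6-methylhept-5-en-2-yl]-4-(methoxymethoxy)-5-methyl-2,3-dihydro-1-benzofuran-7-yl]-2-methylpropan-1-one
Product: 11 1-[(2S)-4,6-dihydroxy-2-[(2S)-2-hydroxy-6-methylhept-5-en-2-yl]-5-methyl-2,3-dihydro-1-benzofuran-7-yl]-2-methylpropan-1-one
Conditions: conc. HCl (3 equiv), MeOH, 25 °C, argon
Reagents that add atoms: none
Why: Acid-catalysed acetal exchange with methanol should free the phenol from its methoxymethyl ether under conditions that a prenyl-type olefin and a tertiary alcohol β to an ether oxygen are expected to tolerate.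

Step 7
Reactants: 11 1-[(2S)-4,6-dihydroxy-2-[(2S)-2-hydroxy-6-methylhept-5-en-2-yl]-5-methyl-2,3-dihydro-1-benzofuran-7-yl]-2-methylpropan-1-one; 12 prenyl acetate (3-methylbut-2-en-1-yl acetate, 1.05 equiv)
Product: 13 (2S,5R)-6-hydroxy-2-[(2S)-2-hydroxy-6-methylhept-5-en-2-yl]-5-methyl-5-(3-methylbut-2-en-1-yl)-7-(2-methylpropanoyl)-2,3-dihydro-1-benzofuran-4(5H)-one
Conditions: Pd2(dba)3·CHCl3 (2.5 mol %), N,N'-(trans-cyclohexane-1,2-diyl)bis[2-(diphenylphosphanyl)benzamide] (7.5 mol %, the enantiomer that gives 5R), Et3N (1.2 equiv), CH2Cl2, 0 °C to rt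
Reagents that add atoms: none
Why: Tsuji–Trost asymmetric allylic alkylation with dearomatisation: the phenoxide should attack the CH2 terminus of the π-prenyl palladium complex through C-5, the ring carbon between the two free hydroxyls, giving the linear prenyl group and an enol-stabilised cyclohexadienone, and the chiral diphosphine selects the face (catalyst control, since the side-chain centres are too remote), the ligand enantiomer being chosen for the 5R product.

Step 8
Reactants: 13 (2S,5R)-6-hydroxy-2-[(2S)-2-hydroxy-6-methylhept-5-en-2-yl]-5-methyl-5-(3-methylbut-2-en-1-yl)-7-(2-methylpropanoyl)-2,3-dihydro-1-benzofuran-4(5H)-one; 12 prenyl acetate (1.2 equiv)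
Product: 14 CNP0250451.1, (2S,5S,7S)-2-[(2S)-2-hydroxy-6-methylhept-5-en-2-yl]-5-methyl-5,7-bis(3-methylbut-2-en-1-yl)-7-(2-methylpropanoyl)-2,3-dihydro-1-benzofuran-4,6(5H,7H)-dione
Conditions: Pd(PPh3)4 (5 mol %), Et3N (1.2 equiv), THF, 40 °C
Reagents that add atoms: none
Why: Tsuji–Trost allylation of the acidic 2-acyl-1,3-dicarbonyl unit at its central carbon C-7 (O-allyl products re-ionise under zerovalent palladium and should funnel to the C-alkylated trione); the new quaternary centre is set by substrate control, the π-prenyl complex approaching the face opposite to the C-5 prenyl group and the C-2 side chain, which lie on the same side, so that the two ring prenyl groups end up trans as in the target.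

**Compound list**

1 | nerol, (2Z)-3,7-dimethylocta-2,6-dien-1-ol | CC(C)=CCC/C(C)=C\CO | starting material
2 | (2R,3S)-2,3-epoxynerol, [(2R,3S)-3-methyl-3-(4-methylpent-3-en-1-yl)oxiran-2-yl]methanol | CC(C)=CCC[C@]1(C)O[C@@H]1CO | intermediate
3 | (2S,3S)-3-methyl-3-(4-methylpent-3-en-1-yl)oxirane-2-carbaldehyde | CC(C)=CCC[C@]1(C)O[C@@H]1C=O | intermediate
4 | 2,4,6-trihydroxytoluene (2-methylbenzene-1,3,5-triol) | Cc1c(O)cc(O)cc1O | starting material
5 | isobutyryl chloride (2-methylpropanoyl chloride) | CC(C)C(Cl)=O | starting material
6 | 1-(2,4,6-trihydroxy-3-methylphenyl)-2-methylpropan-1-one | CC(C)C(=O)c1c(O)cc(O)c(C)c1O | intermediate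
7 | 1-[2,6-dihydroxy-4-(methoxymethoxy)-3-methylphenyl]-2-methylpropan-1-one | CC(C)C(=O)c1c(O)cc(OCOC)c(C)c1O | intermediate
8 | ortho-quinone methide, 3-hydroxy-5-(methoxymethoxy)-4-methyl-6-{[(2R,3S)-3-methyl-3-(4-methylpent-3-en-1-yl)oxiran-2-yl]methylidene}-2-(2-methylpropanoyl)cyclohexa-2,4-dien-1-one | CC(C)=CCC[C@]1(C)O[C@@H]1C=C1C(=O)C(C(=O)C(C)C)=C(O)C(C)=C1OCOC | intermediate
9 | epoxy phenol, 1-[2,6-dihydroxy-4-(methoxymethoxy)-3-methyl-5-{[(2R,3S)-3-methyl-3-(4-methylpent-3-en-1-yl)oxiran-2-yl]methyl}phenyl]-2-methylpropan-1-one | CC(C)=CCC[C@]1(C)O[C@@H]1Cc1c(O)c(C(=O)C(C)C)c(O)c(C)c1OCOC | intermediate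
10 | 1-[(2S)-6-hydroxy-2-[(2S)-2-hydroxy-6-methylhept-5-en-2-yl]-4-(methoxymethoxy)-5-methyl-2,3-dihydro-1-benzofuran-7-yl]-2-methylpropan-1-one | CC(C)=CCC[C@](C)(O)[C@@H]1Cc2c(O1)c(C(=O)C(C)C)c(O)c(C)c2OCOC | intermediate
11 | 1-[(2S)-4,6-dihydroxy-2-[(2S)-2-hydroxy-6-methylhept-5-en-2-yl]-5-methyl-2,3-dihydro-1-benzofuran-7-yl]-2-methylpropan-1-one | CC(C)=CCC[C@](C)(O)[C@@H]1Cc2c(O1)c(C(=O)C(C)C)c(O)c(C)c2O | intermediate
12 | prenyl acetate (3-methylbut-2-en-1-yl acetate) | CC(=O)OCC=C(C)C | starting material
13 | (2S,5R)-6-hydroxy-2-[(2S)-2-hydroxy-6-methylhept-5-en-2-yl]-5-methyl-5-(3-methylbut-2-en-1-yl)-7-(2-methylpropanoyl)-2,3-dihydro-1-benzofuran-4(5H)-one | CC(C)=CCC[C@](C)(O)[C@@H]1CC2=C(O1)C(C(=O)C(C)C)=C(O)[C@@](C)(CC=C(C)C)C2=O | intermediate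
14 | CNP0250451.1, (2S,5S,7S)-2-[(2S)-2-hydroxy-6-methylhept-5-en-2-yl]-5-methyl-5,7-bis(3-methylbut-2-en-1-yl)-7-(2-methylpropanoyl)-2,3-dihydro-1-benzofuran-4,6(5H,7H)-dione | CC(C)=CCC[C@](C)(O)[C@@H]1CC2=C(O1)[C@@](CC=C(C)C)(C(=O)C(C)C)C(=O)[C@@](C)(CC=C(C)C)C2=O | target

Total step count: 8
Longest linear sequence: 6 steps (steps 3 to 8 from 4; the aldehyde branch, steps 1, 2 and 5 to 8 from 1, is equally long)

**Steps most likely to fail**

1. Step 5 (new cascade). What may go wrong: slow condensation of the ketone-deactivated arene with the hindered aldehyde; closure of the phenol onto the epoxide before water is lost, which would keep the benzylic oxygen; coupling of the quinone methide with a second arene instead of hydride transfer. Fallback with known reactions, setting out from 7 and coming back at 10: nerol 1 is converted with PBr3 (Et2O, −10 °C) into neryl bromide F1. C-alkylation of the phenoxide of 7 with it (aq. KOH, 0 °C), the reaction type used to put geranyl and prenyl groups on acylphloroglucinols, gives the C-neryl phenol F2. VO(acac)2 (cat.) and t-BuOOH in CH2Cl2 epoxidise the Z-olefin held by the neighbouring free hydroxyl (hydroxyl-directed epoxidation of ortho-allylphenols) to the racemic cis-epoxide, that is 9 together with the enantiomer of 9 F3. K2CO3 in MeOH closes the ring as in step 5 to racemic material, 10 together with the enantiomer of 10 F4, and preparative chromatography on a chiral stationary phase gives 10. The cap still secures the regiochemistry and the Z-olefin the relative configuration; the absolute configuration then rests on the resolution.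

2. Step 7. What may go wrong: weak facial selection by the ligand; alkylation at oxygen or at the ring-fusion carbon C-3a; a second alkylation. Fallback that gives up catalyst control, setting out from 11 and coming back at 13: the classical dearomatising C-alkylation of acylphloroglucinols (prenyl bromide, NaOMe, MeOH, 0 °C) should give 13 together with the C-5 epimer of 13 F5. The two are diastereomers because the side chain is homochiral, and are separated by preparative HPLC.

3. Step 8. What may go wrong: O-alkylation that does not funnel to carbon; alkylation at C-3a; weak facial bias; retro-Claisen loss of the isobutyryl group from the no longer enolisable product in the presence of acetate. Fallback by decarboxylative allylation, setting out from 13 and coming back at 14: prenyl chloroformate and pyridine (CH2Cl2, −20 °C) acylate the C-6 enol oxygen to the enol prenyl carbonate F6. Pd(PPh3)4 in THF ionises it with loss of carbon dioxide, and the ion pair should recombine at the adjacent carbon C-7 without added base or acetate.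

Further compounds
F1 | step 5 | neryl bromide, (2Z)-1-bromo-3,7-dimethylocta-2,6-diene | CC(C)=CCC/C(C)=C\CBr
F2 | step 5 | C-neryl phenol, 1-{3-[(2Z)-3,7-dimethylocta-2,6-dien-1-yl]-2,6-dihydroxy-4-(methoxymethoxy)-5-methylphenyl}-2-methylpropan-1-one | CC(C)=CCC/C(C)=C\Cc1c(O)c(C(=O)C(C)C)c(O)c(C)c1OCOC
F3 | step 5 | enantiomer of 9, the (2S,3R)-epoxide | CC(C)=CCC[C@@]1(C)O[C@H]1Cc1c(O)c(C(=O)C(C)C)c(O)c(C)c1OCOC
F4 | step 5 | enantiomer of 10, the (2R)-2-[(2R)-2-hydroxy-6-methylhept-5-en-2-yl] dihydrobenzofuran | CC(C)=CCC[C@@](C)(O)[C@H]1Cc2c(O1)c(C(=O)C(C)C)c(O)c(C)c2OCOC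
F5 | step 7 | C-5 epimer of 13, the (2S,5S) compound | CC(C)=CCC[C@](C)(O)[C@@H]1CC2=C(O1)C(C(=O)C(C)C)=C(O)[C@](C)(CC=C(C)C)C2=O
F6 | step 8 | enol prenyl carbonate of 13 at the C-6 oxygen | CC(C)=CCC[C@](C)(O)[C@@H]1CC2=C(O1)C(C(=O)C(C)C)=C(OC(=O)OCC=C(C)C)[C@@](C)(CC=C(C)C)C2=O
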